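The runs were computed with made-up constants; the scatter is artificial.

- Late in the earlier runs the target stands flat, at 36% in larch, 41% in alder and 42% in ash, although the reagent charge rises from 0.072 M to 0.16 M. Here is my quick reckoning for your three flasks.

| flask | starting material | reagent | free catalyst | remark | time |
|---|---|---|---|---|---|
| alder | 0.054 M | 0.108 M | 65 µM | run made earlier |  |
| larch | 0.054 M | 0.072 M | 65 µM | run made earlier |  |
| ash | 0.054 M | 0.16 M | 65 µM | run made earlier |  |
| green | 0.054 M | 0.108 M | 65 µM | everything together at the start | 8.0 h |
| violet | 0.054 M | 0.108 M (fed, over 5.0 h) | 65 µM | all else is in the flask from the start; the feed brings no volume worth counting | 8.0 h |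
| teal | 0.054 M (fed, over 5.0 h) | 0.108 M | 65 µM | all else is in the flask from the start; the feed brings no volume worth counting | 8.0 h |

- alder (time / h: target / %): 0.667: 28; 2.00: 38; 4.00: 39; 6.00: 42; 8.00: 41
- larch (time / h: target / %): 0.833: 25; 1.33: 30; 2.50: 36; 5.00: 36; 10.0: 36
- ash (time / h: target / %): 2.00: 41; 4.00: 43; 6.00: 46; 8.00: 42; 10.0: 42

(readings scatter by 1.5 percentage points)

- the best flask by amount of target, in percent of the starting material charged; "all alike" if 1.5 percentage points covers them all (green / violet / teal / all alike)
- amount of target at the end, in percent of the starting material charged, green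
- amount of target at the end, in percent of the starting material charged, violet
- amount of target at the end, in percent of the starting material charged, teal



- I read the reagent as going two ways: pseudo-first-order to target, with constant k at fixed free catalyst, and second-order to loss. A batch then gives target = c* ln(1 + charge/c*).
- Larch's plateau reading gives 0.00863 M for c*, with that reading's scatter, as the crossover concentration: the [reagent] at which both ways run equally fast, so that target takes the share c*/(c* + [reagent]).
- This returns 41.6% for alder, and so for green, but 47.5% for ash, whose last reading is 42%.
- Reckoned this way, larch's first reading stands for a [reagent] of 0.00823 M, which gives an estimate of k = 0.725 h⁻¹.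
- By this reckoning, violet's feed of 0.0216 M h⁻¹ balances both ways out at [reagent] = 0.0123 M, less than alder's charge, so I expect target to take 41.2% of the feed. With the remainder after the feed, I commit to 96.6%.
- The earlier runs charge 0.054 M, 0.054 M and 0.054 M of starting material, and my reckoning has no term for it. Teal opens with the whole reagent and no starting material, so I give teal no number and, as a judgement, place it below green.
- The forecast differs on violet: green best, with 40%, 24% and 6% for green, violet and teal, holding that “The likeliest cause is catalyst death”.
- The flasks give 40.8% for green, 96.1% for violet and 20.5% for teal, so violet is best. Violet's mean [reagent] over the first 5.0 h is 0.0110 M, and c* turns that into a reckoned target share of 44.0%.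

    catalyst intermediate C → free catalyst + target (k = 94.0 s⁻¹)
    2 catalyst intermediate C ⇌ resting dimer, settled at all times (K = 39000 M⁻¹)
    catalyst intermediate B ⇌ catalyst intermediate C (K = 5.30, k = 0.810 s⁻¹)
    reagent + free catalyst → catalyst intermediate A (k = 4.50 M⁻¹ s⁻¹)
    2 reagent → self-condensation product (k = 0.0110 M⁻¹ s⁻¹)
    starting material + catalyst intermediate A ⇌ catalyst intermediate B (K = 11.0 M⁻¹, k = 1300 M⁻¹ s⁻¹)

- Take violet's neighbour with 1.6 × 10⁻⁵ M of free catalyst. Scaling c* and k with free catalyst gives c* = 0.00212 M, a reckoned [reagent] during the feed of 0.0150 M and a reckoned 33.0% target. The neighbour gives 33.4%.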